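**Plan**
- The pyrrole is traced back to a saturated N-tosyl pyrrolidine (N1, C2 with CO2Me, C3 with the chain C1'–C21', C4, C5); loss of sulfinate and one dehydrogenation restore the aromatic ring.
- In that pyrrolidine two bonds are cut together, C3–C4 in the ring and C1'–C2' in the chain. This is possible because C3 and C1' form the vinyl group of a vinylglycine on C2, one N–C–C tether away from a carboxylic acid, and C2' onward is a plain C20 tail.
- Forward: L-methionine methyl ester receives the N-CH2CH2CO2tBu arm and the tosyl group, the thioether is turned into the vinyl group by sulfoxide pyrolysis, and acid frees the carboxylic acid.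
- Co-electrolysis with henicosanoic acid then closes the only ring (5-exo) and attaches the chain in one operation; DBU and DDQ complete the aromatisation.
- Stereochemistry: C2 comes from L-methionine and C3 is set trans to it in the radical closure; both centres disappear in the achiral target, so neither needs control.

Key step: step 6

Remark: the target is achiral, so the (2S) centre from L-methionine and the C3 centre made in step 6 are carried only as bookkeeping; 14 is written as the imine tautomer without a descriptor at its labile ring carbon.

**Step 1**
Reactants: 1 L-methionine methyl ester hydrochloride; 2 tert-butyl acrylate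
Product: 3 methyl (2S)-2-[(3-tert-butoxy-3-oxopropyl)amino]-4-(methylsulfanyl)butanoate
Conditions: Et3N (1 equiv), MeOH, rt to 40 °C
Reagents that add atoms: none
Why: Aza-Michael addition of the liberated primary amine to the acrylate is reliable in a protic solvent, should stop at monoaddition because the α-branched secondary amine is hindered, and does not touch the α-stereocentre.

**Step 2**
Reactants: 3 methyl (2S)-2-[(3-tert-butoxy-3-oxopropyl)amino]-4-(methylsulfanyl)butanoate; 4 4-toluenesulfonyl chloride
Product: 5 methyl (2S)-2-[(3-tert-butoxy-3-oxopropyl)(4-methylbenzenesulfonyl)amino]-4-(methylsulfanyl)butanoate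
Conditions: Et3N, DMAP (cat.), CH2Cl2, 0 °C to reflux
Reagents that add atoms: none
Why: DMAP-catalysed N-sulfonylation of the secondary amine protects nitrogen against anodic oxidation and installs the later sulfinate leaving group, while the thioether and both esters are inert to TsCl.

**Step 3**
Reactants: 5 methyl (2S)-2-[(3-tert-butoxy-3-oxopropyl)(4-methylbenzenesulfonyl)amino]-4-(methylsulfanyl)butanoate
Product: 6 methyl (2S)-2-[(3-tert-butoxy-3-oxopropyl)(4-methylbenzenesulfonyl)amino]-4-(methanesulfinyl)butanoate (both sulfur epimers)
Conditions: NaIO4 (1.05 equiv), MeOH–H2O, 0 °C to rt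
Reagents that add atoms: NaIO4 (sodium metaperiodate), [Na+].[O-]I(=O)(=O)=O
Why: NaIO4 oxidises dialkyl sulfides chemoselectively to sulfoxides without going on to the sulfone, and the new sulfur stereocentre, formed unselectively, is destroyed in the next step.

**Step 4**
Reactants: 6 methyl (2S)-2-[(3-tert-butoxy-3-oxopropyl)(4-methylbenzenesulfonyl)amino]-4-(methanesulfinyl)butanoate
Product: 7 methyl (2S)-2-[(3-tert-butoxy-3-oxopropyl)(4-methylbenzenesulfonyl)amino]but-3-enoate
Conditions: 1,2-dichlorobenzene, 175 °C, N2 sweep
Reagents that add atoms: none
Why: Thermal syn-elimination of the sulfoxide (sulfoxide pyrolysis, the classical methionine-to-vinylglycine tactic) can only take a β-hydrogen from C3 and so gives the terminal vinyl group; the medium is neutral, which should preserve the double-bond position, and any thermal loss of isobutene merely anticipates step 5.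

**Step 5**
Reactants: 7 methyl (2S)-2-[(3-tert-butoxy-3-oxopropyl)(4-methylbenzenesulfonyl)amino]but-3-enoate
Product: 8 3-{[(2S)-1-methoxy-1-oxobut-3-en-2-yl](4-methylbenzenesulfonyl)amino}propanoic acid
Conditions: TFA, CH2Cl2, 0 °C to rt
Reagents that add atoms: none
Why: Acidolysis of the tert-butyl ester through the tert-butyl cation frees the carboxylic acid without base, so the methyl ester, the sulfonamide and the base-sensitive vinylglycine unit should remain intact.

**Step 6**
Reactants: 8 3-{[(2S)-1-methoxy-1-oxobut-3-en-2-yl](4-methylbenzenesulfonyl)amino}propanoic acid; 9 henicosanoic acid (excess)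
Product: 13 methyl (2S,3S)-3-henicosyl-1-(4-methylbenzenesulfonyl)pyrrolidine-2-carboxylate, via primary C4 radical 10 (not isolated), via icosyl radical 11 (not isolated), via ring-closed C1' radical 12 (not isolated)
Conditions: Pt anode and Pt cathode, undivided cell, constant current (about 0.2 A cm−2) with periodic polarity reversal, 9 (8 equiv), KOH (5 mol% of total acid), MeOH–acetone 4:1, 50 °C
Reagents that add atoms: none
Why: Mixed Kolbe electrolysis: both carboxylates are discharged at the Pt anode and lose CO2, so the primary C4 radical 10 and the icosyl radical 11 arise side by side in the thin reaction layer at the electrode. Radical 10 is a 3-aza-hex-5-enyl radical that closes in 5-exo-trig mode onto the inner vinyl carbon C3 (bond C3–C4, the pyrrolidine ring), and the exocyclic primary radical 12 then combines with 11 (bond C1'–C2'); the closest known reaction type is the co-electrolysis of N-protected 3-(allylamino)propanoic acids with a second acid, which gives 3-alkylpyrrolidines by the same ring closure and cross-coupling. The new C3 centre is set relative to C2 in the chair-like transition state of the hexenyl closure with the C2 ester pseudo-equatorial, which should favour the trans (2S,3S) isomer, and the cis isomer would serve equally because both centres are flattened later. Two selectivities are required: ring closure ahead of intermolecular coupling, which rests on the fast closure of the sulfonamide-tethered radical carrying a substituent at the allylic carbon, and cross-coupling ahead of homo-coupling of 12, which rests on the large excess of the cheap co-acid. The tertiary sulfonamide, the methyl ester and the terminal alkene are not oxidised under Kolbe conditions, primary radicals are not oxidised on to cations, and the non-polar dimer of the co-acid (tetracontane) is removed by filtration and chromatography.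

**Step 7**
Reactants: 13 methyl (2S,3S)-3-henicosyl-1-(4-methylbenzenesulfonyl)pyrrolidine-2-carboxylate
Product: 14 methyl 4-henicosyl-3,4-dihydro-2H-pyrrole-5-carboxylate
Conditions: DBU (3 equiv), DMF, 80 °C
Reagents that add atoms: none
Why: E1cB elimination, in which DBU removes the C2 proton next to the ester and the enolate expels 4-toluenesulfinate from nitrogen, is a known way from N-sulfonyl α-amino esters to α-imino esters and here delivers N-deprotection and the first oxidation level together.

**Step 8**
Reactants: 14 methyl 4-henicosyl-3,4-dihydro-2H-pyrrole-5-carboxylate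
Product: 15 methyl 3-henicosyl-1H-pyrrole-2-carboxylate
Conditions: DDQ (1.1 equiv), toluene, rt to 60 °C
Reagents that add atoms: none
Why: Dehydrogenation of a 1-pyrroline to the pyrrole by hydride abstraction with DDQ (through the enamine tautomer) is a standard aromatisation driven by the gain of aromaticity, the electron-poor pyrrole-2-carboxylate should resist further oxidation, and the last stereocentre is erased.

**Compound list**
1 | L-methionine methyl ester hydrochloride | Cl.CSCC[C@H](N)C(=O)OC | starting material
2 | tert-butyl acrylate | C=CC(=O)OC(C)(C)C | starting material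
3 | methyl (2S)-2-[(3-tert-butoxy-3-oxopropyl)amino]-4-(methylsulfanyl)butanoate | CSCC[C@H](NCCC(=O)OC(C)(C)C)C(=O)OC | intermediate
4 | 4-toluenesulfonyl chloride | Cc1ccc(S(=O)(=O)Cl)cc1 | starting material
5 | methyl (2S)-2-[(3-tert-butoxy-3-oxopropyl)(4-methylbenzenesulfonyl)amino]-4-(methylsulfanyl)butanoate | CSCC[C@H](N(CCC(=O)OC(C)(C)C)S(=O)(=O)c1ccc(C)cc1)C(=O)OC | intermediate
6 | methyl (2S)-2-[(3-tert-butoxy-3-oxopropyl)(4-methylbenzenesulfonyl)amino]-4-(methanesulfinyl)butanoate, both sulfur epimers | CS(=O)CC[C@H](N(CCC(=O)OC(C)(C)C)S(=O)(=O)c1ccc(C)cc1)C(=O)OC | intermediate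
7 | methyl (2S)-2-[(3-tert-butoxy-3-oxopropyl)(4-methylbenzenesulfonyl)amino]but-3-enoate | C=C[C@H](N(CCC(=O)OC(C)(C)C)S(=O)(=O)c1ccc(C)cc1)C(=O)OC | intermediate
8 | 3-{[(2S)-1-methoxy-1-oxobut-3-en-2-yl](4-methylbenzenesulfonyl)amino}propanoic acid | C=C[C@H](N(CCC(=O)O)S(=O)(=O)c1ccc(C)cc1)C(=O)OC | intermediate
9 | henicosanoic acid | CCCCCCCCCCCCCCCCCCCCC(=O)O | starting material
10 | primary C4 radical, not isolated: 2-{[(2S)-1-methoxy-1-oxobut-3-en-2-yl](4-methylbenzenesulfonyl)amino}ethyl radical | C=C[C@H](N(C[CH2])S(=O)(=O)c1ccc(C)cc1)C(=O)OC | intermediate
11 | icosyl radical, not isolated: icosan-1-yl radical | [CH2]CCCCCCCCCCCCCCCCCCC | intermediate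
12 | ring-closed C1' radical, not isolated: [(2S,3S)-2-(methoxycarbonyl)-1-(4-methylbenzenesulfonyl)pyrrolidin-3-yl]methyl radical | COC(=O)[C@@H]1[C@@H]([CH2])CCN1S(=O)(=O)c1ccc(C)cc1 | intermediate
13 | methyl (2S,3S)-3-henicosyl-1-(4-methylbenzenesulfonyl)pyrrolidine-2-carboxylate (trans) | COC(=O)[C@@H]1[C@@H](CCCCCCCCCCCCCCCCCCCCC)CCN1S(=O)(=O)c1ccc(C)cc1 | intermediate
14 | methyl 4-henicosyl-3,4-dihydro-2H-pyrrole-5-carboxylate (imine tautomer, ring CH centre labile) | COC(=O)C1=NCCC1CCCCCCCCCCCCCCCCCCCCC | intermediate
15 | methyl 3-henicosyl-1H-pyrrole-2-carboxylate | CCCCCCCCCCCCCCCCCCCCCc1cc[nH]c1C(=O)OC | target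

**Step count**
Total steps: 8. Longest linear sequence: 8 steps (1 to 15); compounds 2, 4 and 9 are purchased and enter directly.

**Steps most likely to fail**

Step 6. The open-chain radical may couple or be quenched at the electrode before it closes the ring. Homo-coupling of the co-acid may also dominate, and its waxy hydrocarbon dimer may coat the anode and stall the current. The same two bonds can then be made in homogeneous solution by known nickel chemistry.
- Setting out from 8, condensation with N-hydroxyphthalimide (DIC, cat. DMAP, CH2Cl2) gives the redox-active ester 1,3-dioxoisoindolin-2-yl 3-{[(2S)-1-methoxy-1-oxobut-3-en-2-yl](4-methylbenzenesulfonyl)amino}propanoate F1.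
- Purchased 1-bromoicosane is converted with Mg in THF into icosylmagnesium bromide F2, and this with half an equivalent of ZnCl2 into diicosylzinc F3.
- F1, F3 and catalytic NiCl2·glyme with 4,4'-di-tert-butyl-2,2'-bipyridine in THF–DMF at rt (decarboxylative alkyl–alkyl Negishi coupling) should generate radical 10 by single-electron reduction with loss of CO2 and phthalimide anion.
- At the low radical concentration of a catalytic cycle the 5-exo closure to 12 should precede capture by the alkylnickel species, and reductive elimination forms C1'–C2'. The route is rejoined at 13.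

Step 4. At about 175 °C the double bond may migrate into conjugation with the ester, the tert-butyl group may be lost early with ensuing decomposition, or sulfenic acid may add back to the alkene. The elimination can then be run much cooler through a sulfilimine.
- Setting out from thioether 5, chloramine-T (TsNClNa·3H2O, MeOH, rt) gives methyl (2S)-2-[(3-tert-butoxy-3-oxopropyl)(4-methylbenzenesulfonyl)amino]-4-[S-methyl-N-(4-methylbenzenesulfonyl)sulfinimidoyl]butanoate F4.
- Its syn-elimination should proceed in toluene at about 90 to 110 °C and deliver 7, where the route is rejoined; step 3 is skipped.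

Step 7. Deprotonation at the hindered C2–H may be too slow for sulfinate to be expelled, or base-induced ester condensation may compete at the temperature needed. Nitrogen can then be freed reductively and all four hydrogens removed afterwards.
- Setting out from 13, Mg turnings in MeOH under sonication should cleave the N–S bond to give methyl (2S,3S)-3-henicosylpyrrolidine-2-carboxylate F5.
- Activated MnO2 in refluxing THF, a known aromatisation of proline esters, should dehydrogenate F5 directly to the target 15, bypassing 14 and step 8.

**Further compounds**
F1 | step 6 | 1,3-dioxoisoindolin-2-yl 3-{[(2S)-1-methoxy-1-oxobut-3-en-2-yl](4-methylbenzenesulfonyl)amino}propanoate | C=C[C@H](N(CCC(=O)ON1C(=O)c2ccccc2C1=O)S(=O)(=O)c1ccc(C)cc1)C(=O)OC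
F2 | step 6 | icosylmagnesium bromide | CCCCCCCCCCCCCCCCCCCC[Mg]Br
F3 | step 6 | diicosylzinc | CCCCCCCCCCCCCCCCCCCC[Zn]CCCCCCCCCCCCCCCCCCCC
F4 | step 4 | methyl (2S)-2-[(3-tert-butoxy-3-oxopropyl)(4-methylbenzenesulfonyl)amino]-4-[S-methyl-N-(4-methylbenzenesulfonyl)sulfinimidoyl]butanoate, both sulfur epimers | CS(=NS(=O)(=O)c1ccc(C)cc1)CC[C@H](N(CCC(=O)OC(C)(C)C)S(=O)(=O)c1ccc(C)cc1)C(=O)OC
F5 | step 7 | methyl (2S,3S)-3-henicosylpyrrolidine-2-carboxylate | COC(=O)[C@@H]1[C@@H](CCCCCCCCCCCCCCCCCCCCC)CCN1
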